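A direct plan would start from A1, 3,5-dimethoxybenzaldehyde, free one phenol and benzylate it, and join the aldehyde to A2, 3-hydroxyphenylacetic acid, by Perkin condensation, decarboxylation and alkene reduction; this would give the bibenzyl A3, 3-{2-[3-(benzyloxy)-5-methoxyphenyl]ethyl}phenol.
After pivaloylation of ring B, ring A would be dibrominated next to the chain to give the dibromide A4, 3-{2-[3-(benzyloxy)-2,6-dibromo-5-methoxyphenyl]ethyl}phenyl pivalate, and both aryl–CH2 bonds would be made by a twofold Negishi coupling of A4 with the benzylzinc reagent A5, [4-(benzyloxy)benzyl]zinc chloride; ester cleavage and hydrogenolysis would finish.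
Weak point 1, the twofold benzyl coupling of A4 with A5: both C–Br bonds are flanked by the phenethyl chain and an alkoxy group, the second coupling must complete a pentasubstituted ring, and mono-coupling and protodebromination would compete.
Weak point 2, the dibromination that leads to A4: its regiochemistry would rest on the C–H between the two oxygens staying untouched and on an ester on ring B that is put on and taken off for this purpose only.
Weak point 3, the run-up from A1 and A2 to A3: mono-demethylation, benzylation, Perkin condensation, copper–quinoline decarboxylation near 220 °C and diimide reduction would spend about six operations on one C–C bond of a plain bibenzyl.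

**Retrosynthetic overview**
Ring A (phenol numbering: C1–OH, C2–CH2Ar, C3–CH2CH2Ar', C4–CH2Ar, C5–OMe, C6–H) would be assembled rather than substituted. A Danheiser benzannulation of a 2,4-dibenzyl-3-phenethylcyclobutenone with methoxyacetylene forms the C1–C6 and C4–C5 bonds and closes the ring at C1–C2 by 6π electrocyclisation.
The alkyne delivers C5–OMe and C6–H, and the ketene carbonyl becomes the free C1–OH, so the OH/OMe difference comes from two oxygen sources and no selective demethylation is needed.
The cyclobutenone comes from a thermal [2+2] union of two molecules of one ynol ether (both benzyl groups), followed by organolithium addition and hydrolytic carbonyl transposition (the phenethyl chain).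
Ring order: the four-membered ring first, ring A last; ring B and the two p-oxybenzyl rings are bought. There is no aryl halogenation, no cross-coupling at crowded positions, and one kind of protecting group (benzyl ether) that falls in the last step.

Key step: step 7

Remark: the SMILES is taken as the definition of the target (a bibenzyl); ring A is symmetric about the axis through C3 and C6, and the molecule has no stereocentre.

Step 1
Reactants: 1 2-(3-hydroxyphenyl)ethanol
Product: 2 2-[3-(benzyloxy)phenyl]ethanol
Conditions: BnBr (1.05 equiv), K2CO3, acetone, reflux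
Reagents that add atoms: benzyl bromide, BrCc1ccccc1
Why: Williamson etherification, in which K2CO3 deprotonates only the phenol, so the primary alcohol should stay free.

Step 2
Reactants: 2 2-[3-(benzyloxy)phenyl]ethanol
Product: 3 1-(benzyloxy)-3-(2-iodoethyl)benzene
Conditions: PPh3, I2, imidazole, CH2Cl2, 0 °C → rt
Reagents that add atoms: iodine, II
Why: Appel-type iodination converts the primary alcohol into the iodide by SN2 displacement of the alkoxyphosphonium ion and should leave the benzyl ether untouched.

Step 3
Reactants: 4 ethoxyacetylene; 5 4-(benzyloxy)benzyl bromide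
Product: 7 1-(benzyloxy)-4-(3-ethoxyprop-2-yn-1-yl)benzene, via lithium ethoxyacetylide 6 (not isolated)
Conditions: n-BuLi, THF, −78 °C; then 5, DMPU, −78 → 0 °C
Reagents that add atoms: none
Why: SN2 alkylation of a lithium alkoxyacetylide by a reactive benzylic bromide in a dipolar cosolvent should give the 1-ethoxy-1-alkyne, the acetylide being too weak a base to metalate the product.

Step 4
Reactants: 7 1-(benzyloxy)-4-(3-ethoxyprop-2-yn-1-yl)benzene (two molecules)
Product: 9 2,4-bis[4-(benzyloxy)benzyl]-3-ethoxycyclobut-2-en-1-one, via arylmethylketene 8 (not isolated)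
Conditions: xylenes (about 1 M), 125 °C, N2 stream
Reagents that add atoms: none
Why: Thermal retro-ene fragmentation of one molecule of the ethyl ynol ether releases ethene and ketene 8, which a second molecule of 7 should capture in a regioselective [2+2] cycloaddition (its benzyl-bearing carbon bonds to the ketene carbonyl carbon), the classical route from 1-ethoxy-1-alkynes to 2,4-dialkyl-3-ethoxycyclobutenones; the new stereocentre at C4 is racemic and is erased in step 7.

Step 5
Reactants: 3 1-(benzyloxy)-3-(2-iodoethyl)benzene; 9 2,4-bis[4-(benzyloxy)benzyl]-3-ethoxycyclobut-2-en-1-one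
Product: 12 2,4-bis[4-(benzyloxy)benzyl]-3-{2-[3-(benzyloxy)phenyl]ethyl}cyclobut-2-en-1-one, via alkyllithium 10 (not isolated), via tertiary cyclobutenol 11 (not isolated)
Conditions: t-BuLi (2.1 equiv), Et2O/pentane, −78 °C (on 3); then 9 in THF, −78 → −20 °C; then 1 M HCl, THF, rt
Reagents that add atoms: water, O
Why: Iodine–lithium exchange gives the primary alkyllithium, which should add 1,2 to the vinylogous ester carbonyl (enolisation would create an antiaromatic cyclobutadienolate), and dilute acid then hydrolyses the enol ether with loss of water, a 1,3-carbonyl transposition of the Stork–Danheiser type that places the phenethyl group at C3 between the two benzyl-bearing carbons; the stereocentres of 11 are of no consequence and C4 of 12 is racemic.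

Step 6
Reactants: 13 2-chloro-1,1-dimethoxyethane
Product: 15 methoxyacetylene, via sodium methoxyacetylide 14 (not isolated)
Conditions: NaNH2 (3.1 equiv), liquid NH3, −33 °C; evaporate NH3; saturated aqueous NaCl, −20 °C; distil the low-boiling alkyne into cold toluene
Reagents that add atoms: none
Why: Twofold base-induced elimination (of methanol, then of HCl) with NaNH2 gives sodium methoxyacetylide, which is protonated on work-up and distilled, the standard preparation of this volatile ynol ether.

Step 7
Reactants: 12 2,4-bis[4-(benzyloxy)benzyl]-3-{2-[3-(benzyloxy)phenyl]ethyl}cyclobut-2-en-1-one; 15 methoxyacetylene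
Product: 20 3-{2-[3-(benzyloxy)phenyl]ethyl}-2,4-bis[4-(benzyloxy)benzyl]-5-methoxyphenol, via vinylketene 16 (not isolated), via 4-alkenylcyclobutenone 17 (not isolated), via dienylketene 18 (not isolated), via cyclohexa-2,4-dienone 19 (not isolated)
Conditions: 15 (3 equiv), toluene, sealed tube, 80 °C then 110 °C; then KOH, MeOH, rt; aqueous NH4Cl
Reagents that add atoms: none
Why: On heating, 12 should open by 4π electrocyclic cleavage of its C1–C4 bond to vinylketene 16, whose ketene C=C undergoes a regioselective [2+2] cycloaddition with methoxyacetylene (the nucleophilic terminal CH carbon bonds to the ketene carbonyl carbon, the methoxy-bearing carbon to the ketene α-carbon) to give 17, after which a second 4π ring opening gives dienylketene 18, 6π electrocyclisation gives dienone 19 and tautomerisation gives phenol 20. The closest known reaction type is the Danheiser benzannulation of cyclobutenones with alkoxyacetylenes, which delivers resorcinol monoalkyl ethers. Ring A closes by thermal disrotatory 6π electrocyclisation of 18 between the ketene carbon (future C1) and the benzyl-bearing CH terminus (future C2), after the cycloaddition has made the C1–C6 and C4–C5 bonds, so that the alkyne is in effect inserted between the carbonyl carbon and the α-carbon of the four-membered ring. No stereocentre is formed, and the only one of 12 becomes an aromatic carbon. The step needs regioselectivity in the [2+2] event, which the polarisation of ynol ether and ketene secures and which puts C6–H between the two oxygens and OMe meta to OH. It also needs the ketene to be trapped by the alkyne and not by the product phenol, which the excess of alkyne should secure, and the KOH/MeOH treatment would cleave any aryl ester that forms nonetheless.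

Step 8
Reactants: 20 3-{2-[3-(benzyloxy)phenyl]ethyl}-2,4-bis[4-(benzyloxy)benzyl]-5-methoxyphenol
Product: 21 3-[2-(3-hydroxyphenyl)ethyl]-2,4-bis(4-hydroxybenzyl)-5-methoxyphenol (the target)
Conditions: H2 (1 atm), 10% Pd/C, EtOAc/MeOH, rt
Reagents that add atoms: none
Why: Catalytic hydrogenolysis should cleave the three aryl benzyl ethers under neutral conditions, while the aryl methyl ether, the free phenol and the diarylmethane and bibenzyl C–C bonds are inert; no stereocentre is present.

**Compound list**
1 | 2-(3-hydroxyphenyl)ethanol | OCCc1cccc(O)c1 | starting material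
2 | 2-[3-(benzyloxy)phenyl]ethanol | OCCc1cccc(OCc2ccccc2)c1 | intermediate
3 | 1-(benzyloxy)-3-(2-iodoethyl)benzene | ICCc1cccc(OCc2ccccc2)c1 | intermediate
4 | ethoxyacetylene (ethoxyethyne) | CCOC#C | starting material
5 | 4-(benzyloxy)benzyl bromide | BrCc1ccc(OCc2ccccc2)cc1 | starting material
6 | lithium ethoxyacetylide | [Li+].[C-]#COCC | intermediate (not isolated)
7 | 1-(benzyloxy)-4-(3-ethoxyprop-2-yn-1-yl)benzene | CCOC#CCc1ccc(OCc2ccccc2)cc1 | intermediate
8 | 3-[4-(benzyloxy)phenyl]prop-1-en-1-one ([4-(benzyloxy)benzyl]ketene) | O=C=CCc1ccc(OCc2ccccc2)cc1 | intermediate (not isolated)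
9 | 2,4-bis[4-(benzyloxy)benzyl]-3-ethoxycyclobut-2-en-1-one (racemic) | CCOC1=C(Cc2ccc(OCc3ccccc3)cc2)C(=O)C1Cc1ccc(OCc2ccccc2)cc1 | intermediate
10 | {2-[3-(benzyloxy)phenyl]ethyl}lithium | [Li]CCc1cccc(OCc2ccccc2)c1 | intermediate (not isolated)
11 | 2,4-bis[4-(benzyloxy)benzyl]-1-{2-[3-(benzyloxy)phenyl]ethyl}-3-ethoxycyclobut-2-en-1-ol (diastereomer mixture, racemic; lithium alkoxide until the acid quench) | CCOC1=C(Cc2ccc(OCc3ccccc3)cc2)C(O)(CCc2cccc(OCc3ccccc3)c2)C1Cc1ccc(OCc2ccccc2)cc1 | intermediate (not isolated)
12 | 2,4-bis[4-(benzyloxy)benzyl]-3-{2-[3-(benzyloxy)phenyl]ethyl}cyclobut-2-en-1-one (racemic) | O=C1C(Cc2ccc(OCc3ccccc3)cc2)=C(CCc2cccc(OCc3ccccc3)c2)C1Cc1ccc(OCc2ccccc2)cc1 | intermediate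
13 | 2-chloro-1,1-dimethoxyethane (chloroacetaldehyde dimethyl acetal) | COC(CCl)OC | starting material
14 | sodium methoxyacetylide | [Na+].[C-]#COC | intermediate (not isolated)
15 | methoxyacetylene (methoxyethyne) | COC#C | intermediate
16 | (3E)-2-[4-(benzyloxy)benzyl]-3-{2-[3-(benzyloxy)phenyl]ethyl}-5-[4-(benzyloxy)phenyl]penta-1,3-dien-1-one (geometry expected from outward rotation) | O=C=C(Cc1ccc(OCc2ccccc2)cc1)/C(CCc1cccc(OCc2ccccc2)c1)=C/Cc1ccc(OCc2ccccc2)cc1 | intermediate (not isolated)
17 | 4-[4-(benzyloxy)benzyl]-4-{(2E)-5-[3-(benzyloxy)phenyl]-1-[4-(benzyloxy)phenyl]pent-2-en-3-yl}-3-methoxycyclobut-2-en-1-one (racemic) | COC1=CC(=O)C1(Cc1ccc(OCc2ccccc2)cc1)/C(CCc1cccc(OCc2ccccc2)c1)=C/Cc1ccc(OCc2ccccc2)cc1 | intermediate (not isolated)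
18 | (3E,5E)-4-[4-(benzyloxy)benzyl]-5-{2-[3-(benzyloxy)phenyl]ethyl}-7-[4-(benzyloxy)phenyl]-3-methoxyhepta-1,3,5-trien-1-one (geometry required for ring closure) | O=C=C/C(OC)=C(Cc1ccc(OCc2ccccc2)cc1)\C(CCc1cccc(OCc2ccccc2)c1)=C\Cc1ccc(OCc2ccccc2)cc1 | intermediate (not isolated)
19 | 4,6-bis[4-(benzyloxy)benzyl]-5-{2-[3-(benzyloxy)phenyl]ethyl}-3-methoxycyclohexa-2,4-dien-1-one (racemic) | COC1=CC(=O)C(Cc2ccc(OCc3ccccc3)cc2)C(CCc2cccc(OCc3ccccc3)c2)=C1Cc1ccc(OCc2ccccc2)cc1 | intermediate (not isolated)
20 | 3-{2-[3-(benzyloxy)phenyl]ethyl}-2,4-bis[4-(benzyloxy)benzyl]-5-methoxyphenol | COc1cc(O)c(Cc2ccc(OCc3ccccc3)cc2)c(CCc2cccc(OCc3ccccc3)c2)c1Cc1ccc(OCc2ccccc2)cc1 | intermediate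
21 | 3-[2-(3-hydroxyphenyl)ethyl]-2,4-bis(4-hydroxybenzyl)-5-methoxyphenol | COc1cc(O)c(Cc2ccc(O)cc2)c(CCc2cccc(O)c2)c1Cc1ccc(O)cc1 | target

**Step count and risks**
Total step count: 8. Longest linear sequence: 5 steps (steps 3, 4, 5, 7, 8; equally steps 1, 2, 5, 7, 8).

Steps most likely to fail:

1. Step 7 (key step). The low-boiling terminal ynol ether may polymerise or be lost before vinylketene 16 is intercepted, so that 16 recloses to 12, dimerises or acylates the phenol already formed. Slow opening of the crowded intermediate 17 would show as a stalled cascade. Fallback, from 14 and 12 back to 20: sodium methoxyacetylide 14 would be silylated in the flask with Me3SiCl (THF, −40 °C → rt) to (methoxyethynyl)trimethylsilane F1, a distillable ynol ether without the polymerisation-prone terminal C–H that can be used in large excess at 110–140 °C. Its benzannulation with 12 (same regiochemistry, silicon on the carbon that bonds to the ketene carbonyl) would give 3-{2-[3-(benzyloxy)phenyl]ethyl}-2,4-bis[4-(benzyloxy)benzyl]-5-methoxy-6-(trimethylsilyl)phenol F2. Ipso-protodesilylation (CF3CO2H, CH2Cl2, 0 °C), made easy by the flanking OH and OMe groups, would return to 20.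

2. Step 4. At 125 °C the doubly activated CH2 of 7 may allow isomerisation to an allenyl ether, or ketene 8 may oligomerise before it meets a second molecule of 7. Fallback, from 7 back to 9: commercial 3-[4-(benzyloxy)phenyl]propanoic acid F3 would be converted with oxalyl chloride (DMF cat., CH2Cl2) into 3-[4-(benzyloxy)phenyl]propanoyl chloride F4. Ketene 8 would then be generated at 0 °C → rt by dehydrochlorination of the acid chloride with Et3N, added slowly to 7 in Et2O. The same [2+2] cycloaddition would give 9 without heating, and every molecule of 7 would end up in the product.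

3. Step 3. Substitution by the weakly nucleophilic alkoxyacetylide may be sluggish, with electron-transfer or halogen–metal exchange pathways leading to homocoupling of 5, or with base-induced propargyl–allenyl isomerisation of the product. Fallback, from 6 back to 7: 6 would be transmetalated with ZnCl2 to (ethoxyethynyl)zinc chloride F5 and coupled with 5 under Pd(PPh3)4 (zerovalent palladium, 3 mol%) in THF at rt. This is a Negishi alkynyl–benzyl cross-coupling in which oxidative addition, not SN2 attack, activates the bromide, and the zinc acetylide is too weakly basic to isomerise 7.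

**Further compounds**
F1 | step 7 | (methoxyethynyl)trimethylsilane | COC#C[Si](C)(C)C
F2 | step 7 | 3-{2-[3-(benzyloxy)phenyl]ethyl}-2,4-bis[4-(benzyloxy)benzyl]-5-methoxy-6-(trimethylsilyl)phenol | COc1c([Si](C)(C)C)c(O)c(Cc2ccc(OCc3ccccc3)cc2)c(CCc2cccc(OCc3ccccc3)c2)c1Cc1ccc(OCc2ccccc2)cc1
F3 | step 4 | 3-[4-(benzyloxy)phenyl]propanoic acid | OC(=O)CCc1ccc(OCc2ccccc2)cc1
F4 | step 4 | 3-[4-(benzyloxy)phenyl]propanoyl chloride | ClC(=O)CCc1ccc(OCc2ccccc2)cc1
F5 | step 3 | (ethoxyethynyl)zinc chloride | CCOC#C[Zn]Cl
A1 | direct plan | 3,5-dimethoxybenzaldehyde | COc1cc(C=O)cc(OC)c1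
A2 | direct plan | 3-hydroxyphenylacetic acid | OC(=O)Cc1cccc(O)c1
A3 | direct plan | 3-{2-[3-(benzyloxy)-5-methoxyphenyl]ethyl}phenol | Oc1cccc(CCc2cc(OC)cc(OCc3ccccc3)c2)c1
A4 | direct plan | 3-{2-[3-(benzyloxy)-2,6-dibromo-5-methoxyphenyl]ethyl}phenyl pivalate | CC(C)(C)C(=O)Oc1cccc(CCc2c(Br)c(OCc3ccccc3)cc(OC)c2Br)c1
A5 | direct plan | [4-(benzyloxy)benzyl]zinc chloride | Cl[Zn]Cc1ccc(OCc2ccccc2)cc1
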